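**Remark.** Locants C1–C15 are those of the target in germacranolide numbering and are used for every intermediate: C6 carries the lactone oxygen, C7 the C11 branch, C8 the angelate, C10 the tertiary carbinol, C3 the secondary carbinol; C12 is the lactone carbonyl and C13 the exocyclic methylene. The target is taken as (3S,6S,7R,8R,10S), 4Z, with a (Z)-2-methylbut-2-enoate, as written in the SMILES.

## Retrosynthetic overview

- Ring B (ten-membered carbocycle) is closed last at C3–C4 by an intramolecular Nozaki–Hiyama–Kishi reaction of a (Z)-C4 alkenyl iodide with a C3 aldehyde.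
- Ring A (γ-lactone) is closed first, on an acyclic chain, by forming C11–C7: a phosphonoacetate carbanion tethered through O6 opens a trans-7,8-epoxide and is methylenated with formaldehyde in the same flask.
- Enabling feature: O6, C11 and O8 are all cis on C6–C7–C8, so C11 can be delivered from O6 to C7 anti to an epoxide oxygen that stays on C8 as the future angelate oxygen. The epoxide C7–O bond is not in the target; it is made to control C7 and C8 and is cleaved in the key step.
- C10, C1–C3 and C8–C9 come from geraniol (Sharpless epoxidation, hydride opening). C6–C8 are set by a Sharpless kinetic-resolution epoxidation followed by Mitsunobu inversion at C6. C3 is set in the ring-B closure.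

Key step: step 10

## Route

Step 1
Reactants: 1 geraniol
Product: 2 (2S,3S)-2,3-epoxygeraniol
Conditions: Ti(OiPr)4 (cat.), L-(+)-diethyl tartrate (cat.), t-BuOOH, 4 Å MS, CH2Cl2, −20 °C
Reagents that add atoms: tert-butyl hydroperoxide CC(C)(C)OO
Why: Sharpless asymmetric epoxidation of a primary E-allylic alcohol, in which the L-(+)-tartrate titanium complex delivers oxygen to one alkene face and so sets the future C10 (and C9) configuration, while the isolated trisubstituted alkene is not epoxidised.

Step 2
Reactants: 2 (2S,3S)-2,3-epoxygeraniol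
Product: 3 (3S)-3,7-dimethyloct-6-ene-1,3-diol
Conditions: NaAlH2(OCH2CH2OMe)2, THF, 0 °C → rt; aq. Rochelle salt
Reagents that add atoms: none
Why: Regioselective reductive opening of a 2,3-epoxy alcohol, the hydride being delivered from the alkoxyaluminate to the secondary carbon (future C9), so that the tertiary C10–O bond and its configuration are kept and the 1,3-diol results.

Step 3
Reactants: 3 (3S)-3,7-dimethyloct-6-ene-1,3-diol
Product: 4 (3S)-3,7-dimethyl-1,3-bis(triethylsilyloxy)oct-6-ene
Conditions: TESOTf, 2,6-lutidine, CH2Cl2, −78 → 0 °C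
Reagents that add atoms: triethylsilyl trifluoromethanesulfonate CC[Si](CC)(CC)OS(=O)(=O)C(F)(F)F
Why: Silyl ether formation with a silyl triflate and a hindered base should silylate the primary and the tertiary hydroxyl alike, the C10 ether later preventing lactol formation with the C3 aldehyde; no stereocentre is touched.

Step 4
Reactants: 4 (3S)-3,7-dimethyl-1,3-bis(triethylsilyloxy)oct-6-ene
Product: 6 (3S)-3,7-dimethyl-3-(triethylsilyloxy)oct-6-enal, via alkoxysulfonium chloride 5 (not isolated)
Conditions: (COCl)2, DMSO, CH2Cl2, −78 °C; 4, −78 → −30 °C; Et3N, → 0 °C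
Reagents that add atoms: none
Why: Swern oxidation applied directly to a primary triethylsilyl ether, which is exchanged for the alkoxysulfonium ion and oxidised to the aldehyde while the hindered tertiary silyl ether does not react.

Step 5
Reactants: 6 (3S)-3,7-dimethyl-3-(triethylsilyloxy)oct-6-enal; 7 (triphenylphosphoranylidene)acetaldehyde
Product: 8 (2E,5S)-5,9-dimethyl-5-(triethylsilyloxy)deca-2,8-dienal
Conditions: toluene, 80 °C
Reagents that add atoms: none
Why: Wittig olefination with a formyl-stabilised ylide should add C7 and C6 and give the E-enal, as stabilised ylides do.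

Step 6
Reactants: 8 (2E,5S)-5,9-dimethyl-5-(triethylsilyloxy)deca-2,8-dienal; 9 1-propynylmagnesium bromide (CH3C≡CMgBr)
Product: 10 (5E,8S)-8,12-dimethyl-8-(triethylsilyloxy)trideca-5,11-dien-2-yn-4-ol (both C6 epimers)
Conditions: THF, −78 → 0 °C; aq. NH4Cl
Reagents that add atoms: none
Why: 1,2-Addition of an alkynyl Grignard reagent to the enal carbonyl brings in C5, C4 and C15; no control at the new C6 carbinol is sought, both epimers being formed and sorted out by the kinetic resolution in step 8.

Step 7
Reactants: 10 (5E,8S)-8,12-dimethyl-8-(triethylsilyloxy)trideca-5,11-dien-2-yn-4-ol (both C6 epimers)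
Product: 12 (2Z,5E,8S)-2-iodo-8,12-dimethyl-8-(triethylsilyloxy)trideca-2,5,11-trien-4-ol (both C6 epimers), via cyclic alkenylaluminate 11 (not isolated)
Conditions: NaAlH2(OCH2CH2OMe)2, THF, 0 °C → rt; EtOAc; I2, −78 → 0 °C
Reagents that add atoms: iodine II
Why: Hydroxyl-directed trans-hydroalumination of the propargylic alcohol puts hydride on C5 and aluminium on C4 in a five-membered alanate, so that iodinolysis with retention gives the alkenyl iodide with iodine cis to C6 (Z), while the E-7,8-alkene is not reduced.

Step 8
Reactants: 12 (2Z,5E,8S)-2-iodo-8,12-dimethyl-8-(triethylsilyloxy)trideca-2,5,11-trien-4-ol (the 6S epimer reacts)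
Product: 13 (2Z,4R,5R,6R,8S)-5,6-epoxy-2-iodo-8,12-dimethyl-8-(triethylsilyloxy)trideca-2,11-dien-4-ol (erythro; 6R,7R,8R,10S in target locants)
Conditions: Ti(OiPr)4, D-(−)-diisopropyl tartrate, t-BuOOH (0.6 equiv), 4 Å MS, CH2Cl2, −20 °C
Reagents that add atoms: tert-butyl hydroperoxide CC(C)(C)OO
Why: Sharpless kinetic-resolution epoxidation, in which the D-(−)-tartrate titanium complex should epoxidise only the 6S epimer of 12, on the E-7,8-alkene and from the face that gives the erythro epoxy alcohol, so that C7 and C8 are set by the reagent and C6 by the resolution (6S in 12 becomes 6R in 13 only through a change of CIP priorities), while the slow 6R epimer, the cis-substituted electron-poor iodoalkene and the remote alkene are left and the 6R alcohol can be recycled by oxidation and reduction.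

Step 9
Reactants: 13 erythro epoxy alcohol (6R,7R,8R,10S); 14 diethylphosphonoacetic acid
Product: 15 (2Z,4S,5S,6R,8S)-5,6-epoxy-2-iodo-8,12-dimethyl-8-(triethylsilyloxy)trideca-2,11-dien-4-yl (diethoxyphosphoryl)acetate (threo; C6 inverted)
Conditions: PPh3, DIAD, toluene, 0 °C → rt
Reagents that add atoms: none
Why: Mitsunobu esterification, in which the carboxylate displaces the activated C6 oxyphosphonium group in an SN2 reaction, installs the tether with inversion at C6 (6R erythro to 6S threo), which is the relative configuration the key step needs, and leaves the epoxide intact under neutral conditions.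

Step 10
Reactants: 15 threo epoxy phosphonoacetate
Product: 17 (4R,5R)-4-[(1R,3S)-1-hydroxy-3,7-dimethyl-3-(triethylsilyloxy)oct-6-en-1-yl]-5-[(1Z)-2-iodoprop-1-en-1-yl]-3-methylideneoxolan-2-one, via α-phosphono lactone 16 (not isolated)
Conditions: KOtBu (1.0 equiv), THF, 0 → 45 °C; (CH2O)n, 0 °C → rt; aq. NH4Cl
Reagents that add atoms: formaldehyde (as paraformaldehyde) C=O
Why: Proposed new method: KOtBu deprotonates the phosphonoacetate CH2 of 15 and the phosphoryl-stabilised carbanion C11 attacks C7 of the trans-7,8-epoxide from the side opposite the epoxide oxygen (SN2), the liberated C8 alkoxide at once takes the remaining C11 proton, and the regenerated phosphonate carbanion of 16 olefinates formaldehyde (Horner–Wadsworth–Emmons) to the exocyclic C11=C13 methylene. The closest known reaction types are the telescoped intramolecular Michael addition/Horner–Wadsworth–Emmons olefination of ester-tethered phosphonoacetates, which closes the same lactone ring onto an sp2 carbon, and the intermolecular alkylation of phosphonoacetate anions by epoxides. Ring A is closed in the 5-exo-tet mode, the stabilising phosphoryl group being exocyclic, so that the carbanion lone pair can line up with the C7–O bond without a planar ester enolate having to lie within the forming ring. C7 is set by inversion at the epoxide carbon, which with the 6S ester forces the cis ring fusion, C8 keeps the configuration given by the Sharpless epoxidation, and C6 is untouched. The step needs attack at C7 rather than at C8 (6-endo), and it must outrun phosphoryl transfer to O8 and translactonisation to O8; the five-atom tether (exo opening) secures the first, and the fast internal proton transfer, the moderate temperature and the single equivalent of base (no alkoxide is left after the olefination) secure the others.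

Step 11
Reactants: 17 hydroxy α-methylene lactone; 18 angelic acid
Product: 20 (1R,3S)-1-[(2R,3R)-2-[(1Z)-2-iodoprop-1-en-1-yl]-4-methylidene-5-oxooxolan-3-yl]-3,7-dimethyl-3-(triethylsilyloxy)oct-6-en-1-yl (2Z)-2-methylbut-2-enoate, via angelic 2,4,6-trichlorobenzoic anhydride 19 (not isolated)
Conditions: 2,4,6-Cl3C6H2COCl, Et3N, toluene, rt; then 17, 80 °C
Reagents that add atoms: none
Why: Yamaguchi-type mixed-anhydride esterification should acylate the secondary C8 hydroxyl with retention at C8 and without the nucleophilic catalysis that isomerises angelate to tiglate.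

Step 12
Reactants: 20 C8 angelate
Product: 22 (1R,3S)-1-[(2R,3R)-2-[(1Z)-2-iodoprop-1-en-1-yl]-4-methylidene-5-oxooxolan-3-yl]-3-methyl-6-oxo-3-(triethylsilyloxy)hexyl (2Z)-2-methylbut-2-enoate, via ozonide 21 (not isolated)
Conditions: O3, CH2Cl2, −78 °C (Sudan Red 7B end-point); PPh3, −78 °C → rt
Reagents that add atoms: ozone [O-][O+]=O
Why: Ozonolysis with an indicator end-point should cleave only the electron-rich, non-conjugated trisubstituted alkene (cycloaddition, ozonide, reductive work-up) and unmask the C3 aldehyde, the two conjugated ester alkenes and the iodoalkene being much less reactive towards ozone.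

Step 13
Reactants: 22 C3 aldehyde
Product: 23 10-O-triethylsilyl ether of the target (3S,6S,7R,8R,10S)
Conditions: CrCl2 (excess), NiCl2 (cat.), DMSO, rt, high dilution (slow addition)
Reagents that add atoms: none
Why: Nozaki–Hiyama–Kishi reaction, in which oxidative addition of the alkenyl iodide to zerovalent nickel, transmetalation to trivalent chromium and addition to the C3 aldehyde with retention of the Z alkene geometry should close ring B, the cis-fused lactone holding both chain ends on one face; the 3S configuration is expected from attack on the aldehyde face exposed in the folded ring-forming transition state and is the least secure element.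

Step 14
Reactants: 23 10-O-triethylsilyl ether of the target
Product: 24 target, (3S,6S,7R,8R,10S)-3,10-dihydroxy-8-[(2Z)-2-methylbut-2-enoyloxy]germacra-4Z,11(13)-dien-12,6-olide
Conditions: HF·pyridine, pyridine, THF, 0 °C
Reagents that add atoms: none
Why: Fluoride-induced desilylation of the tertiary silyl ether under buffered conditions should leave the lactone, the angelate and the allylic alcohol untouched and affects no stereocentre.

## Compound list

1 | geraniol, (2E)-3,7-dimethylocta-2,6-dien-1-ol | C/C(=C\CO)CCC=C(C)C | starting material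
2 | (2S,3S)-2,3-epoxygeraniol | OC[C@@H]1O[C@@]1(C)CCC=C(C)C | intermediate
3 | (3S)-3,7-dimethyloct-6-ene-1,3-diol | OCC[C@@](C)(O)CCC=C(C)C | intermediate
4 | (3S)-3,7-dimethyl-1,3-bis(triethylsilyloxy)oct-6-ene | CC[Si](CC)(CC)OCC[C@@](C)(O[Si](CC)(CC)CC)CCC=C(C)C | intermediate
5 | [(3S)-3,7-dimethyl-3-(triethylsilyloxy)oct-6-en-1-yl]oxydimethylsulfonium chloride | C[S+](C)OCC[C@@](C)(O[Si](CC)(CC)CC)CCC=C(C)C.[Cl-] | intermediate
6 | (3S)-3,7-dimethyl-3-(triethylsilyloxy)oct-6-enal | O=CC[C@@](C)(O[Si](CC)(CC)CC)CCC=C(C)C | intermediate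
7 | (triphenylphosphoranylidene)acetaldehyde | O=CC=P(c1ccccc1)(c1ccccc1)c1ccccc1 | starting material
8 | (2E,5S)-5,9-dimethyl-5-(triethylsilyloxy)deca-2,8-dienal | O=C/C=C/C[C@@](C)(O[Si](CC)(CC)CC)CCC=C(C)C | intermediate
9 | 1-propynylmagnesium bromide | CC#C[Mg]Br | starting material
10 | (5E,8S)-8,12-dimethyl-8-(triethylsilyloxy)trideca-5,11-dien-2-yn-4-ol, both epimers at C4 (= C6) | CC#CC(O)/C=C/C[C@@](C)(O[Si](CC)(CC)CC)CCC=C(C)C | intermediate
11 | sodium cyclic alkenylaluminate (five-membered O6–Al–C4=C5–C6 ring, two 2-methoxyethoxy groups on aluminium) | [Na+].COCCO[Al-]1(OCCOC)OC(/C=C/C[C@@](C)(O[Si](CC)(CC)CC)CCC=C(C)C)C=C1C | intermediate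
12 | (2Z,5E,8S)-2-iodo-8,12-dimethyl-8-(triethylsilyloxy)trideca-2,5,11-trien-4-ol, both epimers at C4 (= C6) | C/C(I)=C/C(O)/C=C/C[C@@](C)(O[Si](CC)(CC)CC)CCC=C(C)C | intermediate
13 | (2Z,4R,5R,6R,8S)-5,6-epoxy-2-iodo-8,12-dimethyl-8-(triethylsilyloxy)trideca-2,11-dien-4-ol (erythro) | O[C@H](/C=C(/C)I)[C@H]1O[C@@H]1C[C@@](C)(O[Si](CC)(CC)CC)CCC=C(C)C | intermediate
14 | diethylphosphonoacetic acid | CCOP(=O)(CC(=O)O)OCC | starting material
15 | (2Z,4S,5S,6R,8S)-5,6-epoxy-2-iodo-8,12-dimethyl-8-(triethylsilyloxy)trideca-2,11-dien-4-yl (diethoxyphosphoryl)acetate (threo) | CCOP(=O)(OCC)CC(=O)O[C@@H](/C=C(/C)I)[C@H]1O[C@@H]1C[C@@](C)(O[Si](CC)(CC)CC)CCC=C(C)C | intermediate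
16 | 3-(diethoxyphosphoryl) analogue of 17 (C6, C7, C8 as in 17; both epimers at C11) | CCOP(=O)(OCC)C1C(=O)O[C@@H](/C=C(/C)I)[C@H]1[C@H](O)C[C@@](C)(O[Si](CC)(CC)CC)CCC=C(C)C | intermediate
17 | (4R,5R)-4-[(1R,3S)-1-hydroxy-3,7-dimethyl-3-(triethylsilyloxy)oct-6-en-1-yl]-5-[(1Z)-2-iodoprop-1-en-1-yl]-3-methylideneoxolan-2-one (C6, C7, C8 arranged as in the target) | C=C1C(=O)O[C@@H](/C=C(/C)I)[C@H]1[C@H](O)C[C@@](C)(O[Si](CC)(CC)CC)CCC=C(C)C | intermediate
18 | angelic acid, (2Z)-2-methylbut-2-enoic acid | C/C=C(/C)C(=O)O | starting material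
19 | angelic 2,4,6-trichlorobenzoic anhydride | C/C=C(/C)C(=O)OC(=O)c1c(Cl)cc(Cl)cc1Cl | intermediate
20 | (1R,3S)-1-[(2R,3R)-2-[(1Z)-2-iodoprop-1-en-1-yl]-4-methylidene-5-oxooxolan-3-yl]-3,7-dimethyl-3-(triethylsilyloxy)oct-6-en-1-yl (2Z)-2-methylbut-2-enoate | C=C1C(=O)O[C@@H](/C=C(/C)I)[C@H]1[C@H](OC(=O)/C(C)=C\C)C[C@@](C)(O[Si](CC)(CC)CC)CCC=C(C)C | intermediate
21 | ozonide of 20 (3,3-dimethyl-1,2,4-trioxolane at the former terminal alkene) | C=C1C(=O)O[C@@H](/C=C(/C)I)[C@H]1[C@H](OC(=O)/C(C)=C\C)C[C@@](C)(O[Si](CC)(CC)CC)CCC1OOC(C)(C)O1 | intermediate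
22 | (1R,3S)-1-[(2R,3R)-2-[(1Z)-2-iodoprop-1-en-1-yl]-4-methylidene-5-oxooxolan-3-yl]-3-methyl-6-oxo-3-(triethylsilyloxy)hexyl (2Z)-2-methylbut-2-enoate | C=C1C(=O)O[C@@H](/C=C(/C)I)[C@H]1[C@H](OC(=O)/C(C)=C\C)C[C@@](C)(O[Si](CC)(CC)CC)CCC=O | intermediate
23 | 10-O-triethylsilyl ether of the target, (3S,6S,7R,8R,10S) | C=C1C(=O)O[C@H]2/C=C(/C)[C@@H](O)CC[C@](C)(O[Si](CC)(CC)CC)C[C@@H](OC(=O)/C(C)=C\C)[C@@H]12 | intermediate
24 | (3S,6S,7R,8R,10S)-3,10-dihydroxy-8-[(2Z)-2-methylbut-2-enoyloxy]germacra-4Z,11(13)-dien-12,6-olide | C=C1C(=O)O[C@H]2/C=C(/C)[C@@H](O)CC[C@](C)(O)C[C@@H](OC(=O)/C(C)=C\C)[C@@H]12 | target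

## Step count

Total step count: 14. Longest linear sequence: 14 steps (1 → 24).

## Steps most likely to fail

**Step 10 (Proposed new method).** The stabilised carbanion may open the internal epoxide too slowly. Attack at C8, phosphoryl transfer to O8 or base-induced epoxide isomerisation could then take over, and the cis-closing transition state adds strain.

The fallback uses known chemistry, sets out from 13 and comes back at 20, replacing steps 9–11. It is longer, because kinetic radical closures place the C6 and C7 substituents trans, so it is run in the C6-epimeric series and C6 is inverted at the end. Alcohol 13 would be converted at O6 into the 1-ethoxyprop-2-ynyl mixed acetal F1 (3,3-diethoxyprop-1-yne, PPTS). Cp2TiCl (trivalent titanium, made from Cp2TiCl2 and Zn) would open the epoxide reductively to the C7 radical, which closes 5-exo-dig onto the alkyne (titanocene-mediated reductive epoxide opening/radical cyclisation) to the 2-ethoxy-3-methylideneoxolane F2, with C8–OH set free from the epoxide oxygen. The trans closure in this C6-epimeric series gives the target configuration at C7. Angeloylation as in step 11 (with 18) would give F3, aqueous AcOH the lactol F4, and NaClO2 oxidation of its open hydroxy-enal form the hydroxy acid F5, which is used at once. Mitsunobu lactonisation (PPh3, DIAD) would then close the lactone with inversion at the allylic C6 and give 20.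

**Step 13.** The alkenylchromium may add to the C3 aldehyde with poor facial selectivity and give the C3 epimer. The fallback sets out from 22 and comes back at 23. The ring closure is run as planned, and the C3-epimeric alcohol F6 (alone or mixed with 23) would be oxidised with Dess–Martin periodinane to the cyclodecadienone F7. C3 is then set by reagent control in a Corey–Bakshi–Shibata reduction ((R)-Me-CBS oxazaborolidine, BH3·SMe2, the alkenyl group acting as the large substituent), which should return (3S)-23.

**Step 12.** Ozone may lose chemoselectivity and also attack the iodoalkene or the angelate double bond before the end-point. The fallback sets out from 20 and comes back at 22. Catalytic OsO4 with N-methylmorpholine N-oxide should dihydroxylate only the electron-rich trisubstituted alkene to diol F8, and NaIO4 glycol cleavage would then give 22.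

## Further compounds

F1 | step 10 | O6-(1-ethoxyprop-2-yn-1-yl) mixed acetal of 13 (acetal carbon as a mixture) | C#CC(OCC)O[C@H](/C=C(/C)I)[C@H]1O[C@@H]1C[C@@](C)(O[Si](CC)(CC)CC)CCC=C(C)C
F2 | step 10 | 2-ethoxy-3-methylideneoxolane from the radical closure (C6 and C7 substituents trans, C6 epimeric to the target, C7 and C8 as in the target, C8–OH free) | C=C1C(OCC)O[C@H](/C=C(/C)I)[C@H]1[C@H](O)C[C@@](C)(O[Si](CC)(CC)CC)CCC=C(C)C
F3 | step 10 | C8 angelate of F2 | C=C1C(OCC)O[C@H](/C=C(/C)I)[C@H]1[C@H](OC(=O)/C(C)=C\C)C[C@@](C)(O[Si](CC)(CC)CC)CCC=C(C)C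
F4 | step 10 | lactol from F3 (2-hydroxy-3-methylideneoxolane) | C=C1C(O)O[C@H](/C=C(/C)I)[C@H]1[C@H](OC(=O)/C(C)=C\C)C[C@@](C)(O[Si](CC)(CC)CC)CCC=C(C)C
F5 | step 10 | seco hydroxy acid (2-methylidene carboxylic acid with free 6-epi C6–OH and C8 angelate) | C=C(C(=O)O)[C@@H]([C@H](O)/C=C(/C)I)[C@H](OC(=O)/C(C)=C\C)C[C@@](C)(O[Si](CC)(CC)CC)CCC=C(C)C
F6 | step 13 | C3 epimer of 23 | C=C1C(=O)O[C@H]2/C=C(/C)[C@H](O)CC[C@](C)(O[Si](CC)(CC)CC)C[C@@H](OC(=O)/C(C)=C\C)[C@@H]12
F7 | step 13 | C3 ketone (enone) of 23 | C=C1C(=O)O[C@H]2/C=C(/C)C(=O)CC[C@](C)(O[Si](CC)(CC)CC)C[C@@H](OC(=O)/C(C)=C\C)[C@@H]12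
F8 | step 12 | vicinal diol from the terminal trisubstituted alkene of 20 (new carbinol as a mixture) | C=C1C(=O)O[C@@H](/C=C(/C)I)[C@H]1[C@H](OC(=O)/C(C)=C\C)C[C@@](C)(O[Si](CC)(CC)CC)CCC(O)C(C)(C)O
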